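The earlier runs and the new flask were computed with constants of no real substance; scatter was added.

The solid substrate feeds a dissolved stock, and that stock is what you should follow. Three new flasks stand beside the earlier runs birch and cedar.

| setting | birch | cedar | south | south-east | north |
|---|---|---|---|---|---|
| solid substrate | 0.20 M | 0.20 M | 0.20 M | 0.20 M | 0.20 M |
| first nucleophile | 1.2 equiv | 4 equiv | 0.800 equiv | 1.50 equiv | 3.00 equiv |
| second nucleophile | 1.1 equiv | 1.1 equiv | 1.10 equiv | 1.10 equiv | 1.10 equiv |
| remark | run made earlier | run made earlier |  |  |  |
| time |  |  | 2.5 h | 2.5 h | 2.5 h |

- birch (time / min: target / %, solid substrate / %): 6.00: 1, 76; 15.0: 12, 62; 30.0: 21, 46; 50.0: 38, 31; 60.0: 49, 22; 80.0: 67, 4; 120: 88, 0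
- cedar (time / min: target / %, solid substrate / %): 8.00: 5, 70; 12.0: 10, 67; 20.0: 15, 55; 30.0: 23, 48; 50.0: 44, 29; 60.0: 52, 22; 120: 91, 0

(each reading ± 1.5 percentage points)

- as a solid, counted per litre of solution: solid substrate
- at the start none of the solid substrate is in solution
- "hardly changes" means that all values lie within two and a half points (for a concentration: within two and a half percent of the largest)

- amount of target at the end, in percent of the solid substrate charged for south, south-east, north, in this order
- the course of these numbers from the first flask to the last (rises, then falls / rises all the way / falls all the way / hardly changes / falls, then rises)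

Call s the share of the charge that is missing from solid plus target. In birch, s goes from 33.0 % at 30.0 min to 29.0 % at 80.0 min. So replace the curve by its mean, 31.0 %; the ends lie 2 percentage points from it. Over that stretch the target grows by 0.00920 /min as a fraction of the charge, and dividing by the mean stock gives a first-order constant of 0.0297 /min. Cedar, reckoned the same way, gives 0.0352 /min. Let κ be their mean, 0.0324 /min, and τ the natural log of two over κ, 21.4 min: the turnover half-life of the dissolved stock.

The solid in birch falls by 0.00840 /min of the charge, so it is gone by about 84.8 min. Take s there as 29.0 %. Until 2.5 h you then have 3.05 half-lives, which leaves 3.50 % and a ceiling of 96.5 % for the target. Assume that one target takes one first nucleophile: south's 0.800 equiv then makes that reagent the limiting reagent and caps its target at 0.800 of the solid charged, as a fraction.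

The weak link is the assumption that the stock turns wholly into target. At 120 min the decay predicts 9.25 %. Cedar shows 9.00 %, while birch shows 12.0 %, an excess of 2.7 points against a scatter of 1.5 points on each reading, and this gap is built from two readings. I tentatively read this faint excess as a leak to the second nucleophile when less first nucleophile is charged, and I carry it unchanged from birch to south-east. My own figures are therefore just under the cap in south, 93.8 % in south-east and 96.5 % in north.

The forecast gives 78 %, 95 % and 95 %, a course that rises all the way, holding the rate "limited by dissolution and a follow-on step". For south-east it stands 1.2 points above mine.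

The flasks give 78.0 %, 92.0 % and 95.0 %; the course rises all the way.

    starting material ⇌ intermediate (K = 0.0650, k = 5.50 × 10⁻⁴ /s)
    first nucleophile + intermediate → target (k = 2.20 /M/s)
    second nucleophile + intermediate → other capture product (k = 0.100 /M/s)
    solid substrate ⇌ starting material, rate k4*(cs4 - [starting material]) while solid is left; crystals form when [starting material] > cs4 (solubility = 0.0620 M, k = 0.00440 /s)

North holds 3.13 % of starting material at 2.50 h and south-east 3.33 %, against the 3.50 % reckoned from τ. In south, the first nucleophile takes the intermediate 12 times as fast as the second nucleophile at 0.476 h. At 2.50 h, with 2.45 % of its charge left, that ratio is 0.464, and the other capture product in south stands at 17.1 %.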